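(R)-Mevalonolactone ⇒ oxetane ⇒ bicyclic peroxy-acylal; the last step opens that acylal with the side-chain alkylzinc, forming the exocyclic C5–CH2 bond, setting C5 and freeing CO2H. The chirality, E/Z and atom bookkeeping were re-derived by hand on the SMILES strings, not machine-checked.

- Target ⇒ cut the exocyclic C5–CH2 bond: alkylzinc from [(1E,3E,11R)-12-iodo-11-methyldodeca-1,3-dien-1-yl]benzene + (1S,5R)-1,5-dimethyl-2,6,7-trioxabicyclo[3.2.1]octan-3-one.
- Enabling feature: the bridgehead acylal carbon C1 of the trioxabicyclo[3.2.1]octanone (C5 of the target), bonded to peroxide O7 and lactone O2. The 1,2-dioxolane ring is already present, and the fused oxan-2-one ring ties the leaving carboxylate to the C3 arm, so the alkyl group is delivered cis to CH2CO2H.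
- Acylal ⇐ RuO4 oxidation of (1S,5S)-1,5-dimethyl-2,6,7-trioxabicyclo[3.2.1]octane ⇐ perhydrolysis with inversion of 1-[(2R)-2-methyloxetan-2-yl]propan-2-one (all ring–chain tautomers funnel into the one cis-bridged ketal) ⇐ (R)-mevalonolactone, whose six carbons become C5, C4, C3, 3-CH3 and CH2CO2H.
- Side-chain iodide ⇐ (S)-3-bromo-2-methylpropan-1-ol + hept-6-enyl Grignard (Cu), then ozonolysis and Horner–Wadsworth–Emmons olefination with diethyl cinnamylphosphonate.
- Ring order: oxetane (temporary) → 1,2-dioxolane and oxane rings together (bicyclic ketal) → oxane oxidised to lactone → lactone opened in the key step; the phenyl ring is bought.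

Key step: step 13

Assumption: compounds 1, 11, 13 and 18 are bought as such, and perhydrolysis of the 2,2-disubstituted oxetane is taken to occur at the tertiary carbon with inversion.

Step 1
Reactants: 1 (4R)-4-hydroxy-4-methyloxan-2-one [(R)-mevalonolactone]
Product: 2 (3R)-3,5-dihydroxy-N-methoxy-N,3-dimethylpentanamide
Conditions: MeNH(OMe)·HCl, i-PrMgCl, THF, −20 → 0 °C; aq NH4Cl
Reagents that add atoms: N,O-dimethylhydroxylamine hydrochloride, CNOC.Cl
Why: Aminolysis of the δ-lactone by the chloromagnesium amide (Weinreb amide formation) should open the ring without touching the tertiary carbinol stereocentre.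

Step 2
Reactants: 2 (3R)-3,5-dihydroxy-N-methoxy-N,3-dimethylpentanamide
Product: 3 (3R)-3-hydroxy-5-[methoxy(methyl)amino]-3-methyl-5-oxopentyl 4-methylbenzenesulfonate
Conditions: TsCl, Et3N, DMAP (cat.), CH2Cl2, 0 °C
Reagents that add atoms: 4-methylbenzenesulfonyl chloride, Cc1ccc(cc1)S(=O)(=O)Cl
Why: Sulfonylation should be selective for the primary over the tertiary hydroxyl group (steric control) and installs the leaving group for ring closure.

Step 3
Reactants: 3 (3R)-3-hydroxy-5-[methoxy(methyl)amino]-3-methyl-5-oxopentyl 4-methylbenzenesulfonate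
Product: 4 N-methoxy-N-methyl-2-[(2R)-2-methyloxetan-2-yl]acetamide
Conditions: KOt-Bu, THF, 0 °C → rt
Reagents that add atoms: none
Why: Intramolecular Williamson etherification (4-exo-tet) of the tertiary alkoxide on the primary tosylate is the standard oxetane synthesis from 1,3-diol monosulfonates; the C–O bond of the stereocentre is not broken, so its configuration is kept.

Step 4
Reactants: 4 N-methoxy-N-methyl-2-[(2R)-2-methyloxetan-2-yl]acetamide
Product: 6 1-[(2R)-2-methyloxetan-2-yl]propan-2-one, via magnesium hemiaminal 5 (not isolated)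
Conditions: MeMgBr, THF, −20 → 0 °C; cold aq NH4Cl
Reagents that add atoms: methylmagnesium bromide, C[Mg]Br
Why: Weinreb ketone synthesis: the chelated tetrahedral adduct 5 should stop the addition at the ketone level, and the oxetane is inert to the Grignard reagent at low temperature.

Step 5
Reactants: 6 1-[(2R)-2-methyloxetan-2-yl]propan-2-one
Product: 9 (1S,5S)-1,5-dimethyl-2,6,7-trioxabicyclo[3.2.1]octane, via hydroperoxy ketone 7 (not isolated), via peroxyhemiketal 8 (not isolated)
Conditions: H2O2 (anhydrous, Et2O), TMSOTf (cat.), −78 → −20 °C; then PPTS (cat.), 4 Å MS, CH2Cl2, rt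
Reagents that add atoms: hydrogen peroxide, OO
Why: Lewis acid-mediated perhydrolysis of the oxetane should occur at the tertiary carbon with inversion (SN2-like opening), which sets the peroxide-bearing stereocentre (future C3); β-hydroperoxy ketone 7 closes to peroxyhemiketal 8, and acid-catalysed intramolecular ketalisation by the freed hydroxyethyl arm fixes the second bridgehead, because all ring–chain tautomers can converge only on the cis-bridged ketal.

Step 6
Reactants: 9 (1S,5S)-1,5-dimethyl-2,6,7-trioxabicyclo[3.2.1]octane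
Product: 10 (1S,5R)-1,5-dimethyl-2,6,7-trioxabicyclo[3.2.1]octan-3-one
Conditions: RuCl3·xH2O (cat.), NaIO4, CCl4/MeCN/H2O, rt
Reagents that add atoms: sodium periodate (oxygen relayed by RuO4), [Na+].[O-]I(=O)(=O)=O
Why: Ruthenium tetroxide oxidation of an ether α-CH2 to the ester level should act on the only O–CH2 group (C3 of the bicycle) and turn the cyclic ketal into the lactone (acylal) without affecting the peroxide or the stereocentres.

Step 7
Reactants: 11 (2S)-3-bromo-2-methylpropan-1-ol
Product: 12 [(2S)-3-bromo-2-methylpropoxy](tert-butyl)dimethylsilane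
Conditions: TBSCl, imidazole, CH2Cl2, 0 °C → rt
Reagents that add atoms: tert-butyldimethylsilyl chloride, CC(C)(C)[Si](C)(C)Cl
Why: Standard silylation of the primary alcohol; the stereocentre is untouched.

Step 8
Reactants: 12 [(2S)-3-bromo-2-methylpropoxy](tert-butyl)dimethylsilane; 13 7-bromohept-1-ene
Product: 15 tert-butyldimethyl{[(2R)-2-methyldec-9-en-1-yl]oxy}silane, via Grignard reagent 14 (not isolated)
Conditions: 13, Mg, THF; then 12, Li2CuCl4 (cat.), THF/NMP, −10 °C → rt
Reagents that add atoms: none
Why: Copper-catalysed sp3–sp3 cross-coupling of a Grignard reagent with a primary alkyl bromide should extend the chain; the stereocentre lies β to the reacting carbon and is not affected (the descriptor changes only through the priority rules).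

Step 9
Reactants: 15 tert-butyldimethyl{[(2R)-2-methyldec-9-en-1-yl]oxy}silane
Product: 17 (8R)-9-[(tert-butyldimethylsilyl)oxy]-8-methylnonanal, via ozonide 16 (not isolated)
Conditions: O3, CH2Cl2, −78 °C; PPh3, −78 °C → rt
Reagents that add atoms: ozone, [O-][O+]=O
Why: Ozonolysis of the terminal alkene with reductive work-up of ozonide 16 should give the aldehyde one carbon shorter; silyl ether and stereocentre are inert.

Step 10
Reactants: 17 (8R)-9-[(tert-butyldimethylsilyl)oxy]-8-methylnonanal; 18 diethyl [(2E)-3-phenylprop-2-en-1-yl]phosphonate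
Product: 20 tert-butyldimethyl{[(2R,9E,11E)-2-methyl-12-phenyldodeca-9,11-dien-1-yl]oxy}silane, via lithiated phosphonate 19 (not isolated)
Conditions: 18, LiHMDS, THF, −78 °C; then 17, −78 °C → rt
Reagents that add atoms: none
Why: Horner–Wadsworth–Emmons olefination with the allylic phosphonate anion should form the new disubstituted double bond with E selectivity, the cinnamyl E geometry being carried over from 18.

Step 11
Reactants: 20 tert-butyldimethyl{[(2R,9E,11E)-2-methyl-12-phenyldodeca-9,11-dien-1-yl]oxy}silane
Product: 21 (2R,9E,11E)-2-methyl-12-phenyldodeca-9,11-dien-1-ol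
Conditions: TBAF, THF, 0 °C → rt
Reagents that add atoms: none
Why: Fluoride-mediated cleavage of the silyl ether; diene and stereocentre are unaffected.

Step 12
Reactants: 21 (2R,9E,11E)-2-methyl-12-phenyldodeca-9,11-dien-1-ol
Product: 22 [(1E,3E,11R)-12-iodo-11-methyldodeca-1,3-dien-1-yl]benzene
Conditions: PPh3, imidazole, I2, CH2Cl2, 0 °C, dark
Reagents that add atoms: iodine, II
Why: Appel-type iodination should convert the primary alcohol into the iodide by SN2 at CH2, away from the stereocentre.

Step 13
Reactants: 22 [(1E,3E,11R)-12-iodo-11-methyldodeca-1,3-dien-1-yl]benzene; 10 (1S,5R)-1,5-dimethyl-2,6,7-trioxabicyclo[3.2.1]octan-3-one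
Product: 26 2-[(3R,5R)-3,5-dimethyl-5-[(2R,9E,11E)-2-methyl-12-phenyldodeca-9,11-dien-1-yl]-1,2-dioxolan-3-yl]acetic acid (target), via dialkylzinc 23 (not isolated), via alkylzinc triflate 24 (not isolated), via zinc carboxylate 25 (not isolated)
Conditions: 22, Et2Zn, CuI (cat.), 50 °C, volatiles removed; Zn(OTf)2, CH2Cl2/toluene, rt; then 10, −40 → 0 °C; 0.5 M HCl
Reagents that add atoms: none
Why: Proposed new method: the Lewis-acidic alkylzinc triflate 24 should bind the lactone carbonyl of acylal 10 and ionise the bridgehead C1–O2 (acyloxy) bond, which gives a 1,2-dioxolan-3-ylium (peroxycarbenium) ion whose counter-ion is the alkyl(carboxylato)zincate that stays tied to C3 through the CH2CO2 arm; collapse of this tethered ion pair moves the primary alkyl group from zinc to the cationic carbon on the face from which the carboxylate left (SNi-type retention) and leaves zinc carboxylate 25, the salt of the target. The closest known reaction types are the zinc halide-catalysed SN1 alkylation of tertiary alkyl chlorides by dialkylzincs (collapse of a carbocation–alkylzincate ion pair), the retentive alkylative opening of bicyclic ketals by organoaluminium reagents, and the Lewis acid-mediated substitution of 3-alkoxy-1,2-dioxolanes by way of peroxycarbenium ions. No ring is closed: the oxan-2-one ring of the bicycle is opened and the 1,2-dioxolane inside it is kept. The one new stereocentre, quaternary C5, is controlled by C3, because the zinc that carries the alkyl group is held by the C3 acetate arm and can reach only the cis face of the planar cation; this puts the side chain cis to CH2CO2H and the two ring methyl groups cis, as in the target. The step needs ionisation of C–O(acyl) in preference to C–OO, and C-alkyl transfer in preference to β-hydride transfer or attack at the O–O bond; the first is secured by the carboxylate being the far better leaving group and the acyl oxygen the poorer cation-stabilising group, the second is sought with zinc (a weak hydride donor that leaves dialkyl peroxides alone), one alkyl group per zinc, an iodide-free reagent and low temperature.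

Compound list
1 | (4R)-4-hydroxy-4-methyloxan-2-one [(R)-mevalonolactone] | C[C@@]1(O)CCOC(=O)C1 | starting material
2 | (3R)-3,5-dihydroxy-N-methoxy-N,3-dimethylpentanamide | C[C@@](O)(CCO)CC(=O)N(C)OC | intermediate
3 | (3R)-3-hydroxy-5-[methoxy(methyl)amino]-3-methyl-5-oxopentyl 4-methylbenzenesulfonate | C[C@@](O)(CCOS(=O)(=O)c1ccc(C)cc1)CC(=O)N(C)OC | intermediate
4 | N-methoxy-N-methyl-2-[(2R)-2-methyloxetan-2-yl]acetamide | C[C@]1(CC(=O)N(C)OC)CCO1 | intermediate
5 | bromomagnesium 2-[methoxy(methyl)amino]-1-[(2R)-2-methyloxetan-2-yl]propan-2-olate (tetrahedral adduct, not isolated) | C[C@]1(CC(C)(O[Mg]Br)N(C)OC)CCO1 | intermediate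
6 | 1-[(2R)-2-methyloxetan-2-yl]propan-2-one | C[C@]1(CC(C)=O)CCO1 | intermediate
7 | (4S)-4-hydroperoxy-6-hydroxy-4-methylhexan-2-one (not isolated) | C[C@@](OO)(CC(C)=O)CCO | intermediate
8 | (5S)-5-(2-hydroxyethyl)-3,5-dimethyl-1,2-dioxolan-3-ol, both epimers at C3 (not isolated) | CC1(O)C[C@](C)(CCO)OO1 | intermediate
9 | (1S,5S)-1,5-dimethyl-2,6,7-trioxabicyclo[3.2.1]octane | C[C@]12C[C@](C)(CCO1)OO2 | intermediate
10 | (1S,5R)-1,5-dimethyl-2,6,7-trioxabicyclo[3.2.1]octan-3-one | C[C@]12C[C@](C)(CC(=O)O1)OO2 | intermediate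
11 | (2S)-3-bromo-2-methylpropan-1-ol | C[C@H](CBr)CO | starting material
12 | [(2S)-3-bromo-2-methylpropoxy](tert-butyl)dimethylsilane | C[C@H](CBr)CO[Si](C)(C)C(C)(C)C | intermediate
13 | 7-bromohept-1-ene | C=CCCCCCBr | starting material
14 | hept-6-en-1-ylmagnesium bromide (not isolated) | C=CCCCCC[Mg]Br | intermediate
15 | tert-butyldimethyl{[(2R)-2-methyldec-9-en-1-yl]oxy}silane | C[C@H](CCCCCCC=C)CO[Si](C)(C)C(C)(C)C | intermediate
16 | tert-butyldimethyl{[(2R)-2-methyl-8-(1,2,4-trioxolan-3-yl)octyl]oxy}silane (ozonide, not isolated) | C[C@H](CCCCCCC1OCOO1)CO[Si](C)(C)C(C)(C)C | intermediate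
17 | (8R)-9-[(tert-butyldimethylsilyl)oxy]-8-methylnonanal | C[C@H](CCCCCCC=O)CO[Si](C)(C)C(C)(C)C | intermediate
18 | diethyl [(2E)-3-phenylprop-2-en-1-yl]phosphonate | CCOP(=O)(C/C=C/c1ccccc1)OCC | starting material
19 | diethyl [(2E)-1-lithio-3-phenylprop-2-en-1-yl]phosphonate (not isolated) | [Li]C(/C=C/c1ccccc1)P(=O)(OCC)OCC | intermediate
20 | tert-butyldimethyl{[(2R,9E,11E)-2-methyl-12-phenyldodeca-9,11-dien-1-yl]oxy}silane | C[C@H](CCCCCC/C=C/C=C/c1ccccc1)CO[Si](C)(C)C(C)(C)C | intermediate
21 | (2R,9E,11E)-2-methyl-12-phenyldodeca-9,11-dien-1-ol | C[C@H](CCCCCC/C=C/C=C/c1ccccc1)CO | intermediate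
22 | [(1E,3E,11R)-12-iodo-11-methyldodeca-1,3-dien-1-yl]benzene | C[C@H](CCCCCC/C=C/C=C/c1ccccc1)CI | intermediate
23 | bis[(2R,9E,11E)-2-methyl-12-phenyldodeca-9,11-dien-1-yl]zinc (not isolated) | C[C@H](CCCCCC/C=C/C=C/c1ccccc1)C[Zn]C[C@H](C)CCCCCC/C=C/C=C/c1ccccc1 | intermediate
24 | [(2R,9E,11E)-2-methyl-12-phenyldodeca-9,11-dien-1-yl]zinc trifluoromethanesulfonate (not isolated) | C[C@H](CCCCCC/C=C/C=C/c1ccccc1)C[Zn]OS(=O)(=O)C(F)(F)F | intermediate
25 | (trifluoromethanesulfonato)zinc 2-[(3R,5R)-3,5-dimethyl-5-[(2R,9E,11E)-2-methyl-12-phenyldodeca-9,11-dien-1-yl]-1,2-dioxolan-3-yl]acetate (not isolated) | C[C@H](CCCCCC/C=C/C=C/c1ccccc1)C[C@]1(C)C[C@](C)(CC(=O)O[Zn]OS(=O)(=O)C(F)(F)F)OO1 | intermediate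
26 | 2-[(3R,5R)-3,5-dimethyl-5-[(2R,9E,11E)-2-methyl-12-phenyldodeca-9,11-dien-1-yl]-1,2-dioxolan-3-yl]acetic acid | C[C@H](CCCCCC/C=C/C=C/c1ccccc1)C[C@]1(C)C[C@](C)(CC(=O)O)OO1 | target

Total step count: 13. Longest linear sequence: 7 steps (steps 1–6 and 13, or steps 7–12 and 13).

Steps most likely to fail

Step 13 (proposed new method). The peroxycarbenium ion may be reduced by β-hydride transfer from the alkylzinc instead of being alkylated, the ion pair may lose its facial memory, or the acylal may fragment under Lewis acid. The fallback uses known chemistry only; it sets out from ketone 6 and iodide 22 and comes back at 26. Iodide 22 would be converted (Mg, THF) into [(2R,9E,11E)-2-methyl-12-phenyldodeca-9,11-dien-1-yl]magnesium iodide F1. Grignard addition of F1 to ketone 6 (LaCl3·2LiCl, THF, −78 °C) forms the same C–C bond and should give (4R,11E,13E)-2,4-dimethyl-1-[(2R)-2-methyloxetan-2-yl]-14-phenyltetradeca-11,13-dien-2-ol F2 as a pair of carbinol epimers. Lewis acid-mediated perhydrolysis of the oxetane (ethereal H2O2, TMSOTf cat., −78 → −20 °C; inversion, as in step 5) should give (3S,7R,14E,16E)-3-hydroperoxy-3,5,7-trimethyl-17-phenylheptadeca-14,16-diene-1,5-diol F3. Acid-catalysed cyclisation of F3 (TsOH cat., CH2Cl2), in which the hydroperoxide captures the tertiary cation formed at the carbinol carbon, closes the 1,2-dioxolane without facial control. The cis isomer 2-{(3S,5R)-3,5-dimethyl-5-[(2R,9E,11E)-2-methyl-12-phenyldodeca-9,11-dien-1-yl]-1,2-dioxolan-3-yl}ethan-1-ol F4 would therefore have to be separated from its C5 epimer by chromatography. Oxidation of F4 (TEMPO cat., PhI(OAc)2, MeCN/H2O) then gives 26.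

Step 6. C–H oxidation next to the ketal oxygen may be sluggish, or the acylal may be opened hydrolytically in the aqueous oxidising medium. The fallback sets out from 9 and comes back at 10. Acid-catalysed methanolysis (MeOH, CSA cat.) should open the ketal bridge to 2-[(3S)-5-methoxy-3,5-dimethyl-1,2-dioxolan-3-yl]ethan-1-ol F5. Oxidation of the freed primary alcohol (TEMPO cat., PhI(OAc)2, CH2Cl2/H2O) gives 2-[(3R)-5-methoxy-3,5-dimethyl-1,2-dioxolan-3-yl]acetic acid F6. Acid-catalysed lactonisation of F6 (CSA cat., 4 Å MS, CH2Cl2) with loss of methanol closes the bicyclic acylal 10.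

Step 5. Stereochemical fidelity may be eroded by SN1 ionisation at the tertiary oxetane carbon, or the oxetane may open by β-elimination towards the ketone instead of by substitution. The fallback sets out from 6 and comes back at 9 by way of 8. Deliberate β-elimination (DBU, CH2Cl2) converts 6 into (3E)-6-hydroxy-4-methylhex-3-en-2-one F7. Amine-catalysed asymmetric hydroperoxidation of this enone (9-amino-9-deoxy-epi-cinchona alkaloid salt, aq H2O2, dioxane; the pseudoenantiomer that gives the 5S centre) should give peroxyhemiketal 8 by conjugate addition and ring closure. Ketalisation of 8 as in step 5 (PPTS cat., 4 Å MS) gives 9; the enantioselectivity on this β,β-disubstituted enone would have to be established.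

Further compounds
F1 | step 13 | [(2R,9E,11E)-2-methyl-12-phenyldodeca-9,11-dien-1-yl]magnesium iodide | C[C@H](CCCCCC/C=C/C=C/c1ccccc1)C[Mg]I
F2 | step 13 | (4R,11E,13E)-2,4-dimethyl-1-[(2R)-2-methyloxetan-2-yl]-14-phenyltetradeca-11,13-dien-2-ol (both C2 epimers) | C[C@H](CCCCCC/C=C/C=C/c1ccccc1)CC(C)(O)C[C@@]1(C)CCO1
F3 | step 13 | (3S,7R,14E,16E)-3-hydroperoxy-3,5,7-trimethyl-17-phenylheptadeca-14,16-diene-1,5-diol (both C5 epimers) | C[C@H](CCCCCC/C=C/C=C/c1ccccc1)CC(C)(O)C[C@@](C)(OO)CCO
F4 | step 13 | 2-{(3S,5R)-3,5-dimethyl-5-[(2R,9E,11E)-2-methyl-12-phenyldodeca-9,11-dien-1-yl]-1,2-dioxolan-3-yl}ethan-1-ol | C[C@H](CCCCCC/C=C/C=C/c1ccccc1)C[C@]1(C)C[C@](C)(CCO)OO1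
F5 | step 6 | 2-[(3S)-5-methoxy-3,5-dimethyl-1,2-dioxolan-3-yl]ethan-1-ol (both C5 epimers) | COC1(C)C[C@](C)(CCO)OO1
F6 | step 6 | 2-[(3R)-5-methoxy-3,5-dimethyl-1,2-dioxolan-3-yl]acetic acid (both C5 epimers) | COC1(C)C[C@](C)(CC(=O)O)OO1
F7 | step 5 | (3E)-6-hydroxy-4-methylhex-3-en-2-one | CC(=O)/C=C(\C)CCO
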